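(The earlier runs and the new flask were generated by integration for substances that don't exist, noise included.)

At 8.0 min ash and cedar are to be read, but the runs stop at 4.00 min, so the substrate curve has to be carried a further 4.00 min.

| flask | substrate | partner | protic impurity | remark | time |
|---|---|---|---|---|---|
| autumn | 0.25 M | 0.13 M | 0.25 M | run made earlier |  |
| dawn | 0.25 M | 0.27 M | 0.25 M | run made earlier |  |
| noon | 0.25 M | 0.39 M | 0.25 M | run made earlier |  |
| ash | 0.25 M | 0.440 M | 0.250 M |  | 8.0 min |
| cedar | 0.25 M | 0.170 M | 0.250 M |  | 8.0 min |

- autumn (time / min: target / %, substrate / %, open intermediate / %): 0.333: 0, 99, 5; 0.667: 0, 94, 6; 1.00: 0, 87, 11; 2.00: 0, 85, 19; 4.00: 2, 77, 23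
- dawn (time / min: target / %, substrate / %, open intermediate / %): 0.833: 3, 92, 10; 1.50: 0, 89, 15; 2.50: 1, 81, 20; 3.00: 2, 78, 21; 4.00: 0, 75, 25
- noon (time / min: target / %, substrate / %, open intermediate / %): 0.333: 0, 96, 4; 0.667: 0, 95, 10; 1.00: 0, 90, 9; 2.00: 0, 84, 14; 4.00: 2, 77, 25

(each reading ± 1.5 percentage points)

- which of these there is most of at the end, counted by the substrate in it, ash (substrate / target / open intermediate)
- which of these there is most of at the end, counted by the substrate in it, cedar (substrate / target / open intermediate)
- amount of the one of these that there is most of at the end, in percent of the substrate charged, ash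
- amount of the one of these that there is most of at the end, in percent of the substrate charged, cedar



Autumn and noon differ by a factor of 3.00 in c(partner), yet by 2.00 min they have lost 15.0 % and 16.0 % of the substrate, and by 4.00 min each stands at 77 %. Pooled, the first window loses 15.5 % of the substrate; with 23.0 % lost by 4.00 min, the equal second window loses 7.5 percentage points. Their ratio reads 0.484: this is the carry-over ratio, the part of one window's substrate loss that the next equal window repeats. It is less than one, so the readings bend as a first-order relaxation does, and the windows sum to a reckoned plateau of 70.0 % substrate, a figure that carries the scatter of those readings.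

Going round twice more, the next windows are reckoned to lose 3.6 points and 1.8 points. That reckons substrate at 71.6 % at 8.0 min in ash and in cedar, more than the 28.4 % left for open intermediate and target together. This reckoning therefore answers substrate for both flasks.

Was one number enough? Taken run by run, the ratio is 0.533 in autumn and 0.437 in noon, giving 70.5 % and 72.6 %. That gap of 2.1 points is set against a scatter of 1.5 points on each reading. But ash, at 0.440 M partner, lies above noon's 0.39 M, and the ratio says nothing of target, whose last readings are 2 %, 0 % and 2 %.

The forecast also names substrate for ash and substrate for cedar, but at 58 % (51 % to 64 %) and 59 % (53 % to 65 %), and in its words, “The first step therefore looks zero order in partner”. The reckoning above stands higher than both ranges.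

Ash gives substrate at 69.5 % and cedar substrate at 71.3 %, both higher than the forecast's ranges.

    partner → second intermediate (k = 8.20 × 10⁻⁴ s⁻¹)
    open intermediate + second intermediate → target (k = 0.0160 M⁻¹ s⁻¹)
    substrate ⇌ open intermediate (K = 0.410, k = 0.00190 s⁻¹)
    partner + protic impurity → quenched reagent (k = 0.0350 M⁻¹ s⁻¹)

The reckoned 71.6 % stands 2.1 points above ash, which holds 6.62 % target, and 0.30 points above cedar, which holds 2.01 %. The neighbouring flask is cedar read at 30 min, after 15.0 windows, so the reckoning there is the reckoned plateau 70.0 %. Taken on the part not turned to target, 6.87 %, it gives 65.2 %. That flask gives 66.3 % substrate beside 26.9 % open intermediate, with 0.018 % of the partner charge left.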